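Readings and results were computed for an exercise; noise was put on by code.

4 questions stand on this flask, which is the winter run, followed so far.

all flasks: free catalyst 0.2 mol%
- winter: starting material 2 M; second substrate 0.50 equiv; the very flask that is asked about, followed so far
- flask: starting material 2.0 M; second substrate 0.500 equiv; time 2.0 d

winter run (percent of the starting material charged): time / h: target / % = 4.00: 8.8; 6.00: 12.5; 10.0: 18.5; 20.0: 24.6; 30.0: 27.9; 50.0: 29.9

(standard deviation of a reading: 0.5 percentage points)

- west: at 2.0 d take out 90 % of the target then present, then wait 50 h
- north-east: at 2.0 d add free catalyst, 100 % of the amount charged, then wait 50 h
- south: change nothing and wait 50 h more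

1. target, in percent of the starting material first charged, at 2.0 d
2. the option that brings most further target ("none" if no option brings more than 2 percentage points) (west / north-east / south / none)
3. target present, with what was taken out counted in, in percent of the starting material first charged, after west
4. target present, with what was taken out counted in, in percent of the starting material first charged, after south

- target taken out counts as made
- the analysis behind the earlier runs scatters by 0.5 percentage points, standard deviation
- additions bring no volume worth counting

**How fast does the winter run go?** Let r be the rate of target formation, as a fraction of the charged starting material per hour. Between 4.00 h and 6.00 h, r is 0.0185 h⁻¹. Between 30.0 h and 50.0 h, r is 0.00100 h⁻¹.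

**What do you carry from that?** I carry h, the rate half-life: the time in which r drops to half. The midpoints of those windows lie 35.0 h apart, so the readings give h = 8.31 h. By 2.0 d the winter run has lived 5.77 half-lives.

**But how firm is h?** Not very. The late window rests on a rise of 2 percentage points, and that difference scatters by 0.71 points. So h is a reading, not a sharp constant.

**What does waiting bring?** A rate that keeps halving has a remainder of r·h/ln(2) still to give. At 2.0 d, r has fallen to 5.13 × 10⁻⁴ h⁻¹, so the remainder is 0.62 points. My own reckoning puts the flask at 29.8 % now and at 30.4 % after south.

**Why does r fall?** The readings do not say. They come from one run at one charge, and they show r falling. An equilibrium being approached and a catalyst being lost can both bend a curve like this. Taking target out tests the first, and adding free catalyst tests the second. I put no number on either.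

The forecast does choose: “The run fits a reversible reaction better than a dying catalyst.” It gives 29.8 % now, 30.4 % after south and 39.8 % after west, and it names west.

    second substrate + free catalyst ⇌ catalyst intermediate B (K = 1.30 M⁻¹, k = 440 M⁻¹ h⁻¹)
    catalyst intermediate A → free catalyst + target (k = 61.0 h⁻¹)
    catalyst intermediate B → free catalyst + second product (k = 14.0 h⁻¹)
    starting material + catalyst intermediate B → spent catalyst (k = 0.140 M⁻¹ h⁻¹)
    starting material + free catalyst ⇌ catalyst intermediate A (K = 0.410 M⁻¹, k = 350 M⁻¹ h⁻¹)

The flask gives 29.7 % now, and 30.3 % after south or 30.3 % after west. Each of those gains 0.61 points, against a remainder of 0.62 points. The option north-east brings 40 points. At 48.0 h, free catalyst stands at 0.717 % of its charge and spent catalyst, the off-cycle form, at 98.2 %. With the same h and r taken in proportion to the catalyst charge, a neighbour flask charged with 0.05 mol% free catalyst, a quarter of this charge, reckons to 7.43 %, and it gives 6.83 %. Left for 480 h, this flask holds 30.4 % target and 69.4 % starting material, with spent catalyst at 100 %.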